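All runs were generated by integration with made-up constants; noise was put on by code.

Take the time of reading, 12 min, at which the earlier runs still hold 14.2% to 43.5% of their substrate, and work in the odds, [target]/[substrate], the quantity that a second-order integrated rate law makes grow in proportion to time when the charges are equal, as they are here at 1.00 equiv.

| flask | substrate | reagent | free catalyst | remark | time |
|---|---|---|---|---|---|
| eta | 0.093 mM | 1 equiv | 0.05 mol% | run made earlier |  |
| epsilon | 0.31 mM | 1 equiv | 0.05 mol% | run made earlier |  |
| beta | 0.95 mM | 1 equiv | 0.05 mol% | run made earlier |  |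
| winter | 0.60 mM | 1.00 equiv | 0.05 mol% |  | 12 min |
| spring | 0.12 mM | 1.00 equiv | 0.05 mol% |  | 12 min |
| summer | 0.20 mM | 1.00 equiv | 0.05 mol% |  | 12 min |
| dawn | 0.80 mM | 1.00 equiv | 0.05 mol% |  | 12 min |
| dusk | 0.30 mM | 1.00 equiv | 0.05 mol% |  | 12 min |

| run | time / min | target / % | substrate / % |
|---|---|---|---|
| eta | 2.50 | 28.2 | 72.6 |
| eta | 5.00 | 40.5 | 59.9 |
| eta | 8.00 | 50.5 | 48.6 |
| eta | 10.0 | 54.3 | 45.5 |
| eta | 12.0 | 59.2 | 43.5 |
| epsilon | 1.00 | 26.5 | 74.8 |
| epsilon | 2.00 | 38.3 | 61.5 |
| epsilon | 3.00 | 48.1 | 53.1 |
| epsilon | 6.00 | 62.8 | 37.8 |
| epsilon | 12.0 | 75.5 | 23.5 |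
| beta | 1.00 | 28.8 | 70.2 |
| beta | 2.00 | 41.8 | 55.9 |
| beta | 3.00 | 53.5 | 47.0 |
| beta | 6.00 | 72.9 | 28.7 |
| beta | 12.0 | 85.8 | 14.2 |

(standard deviation of a reading: 1 percentage point)



1. all flasks from highest to lowest amount of target, in percent of the substrate charged, at 12 min (winter / spring / summer / dawn / dusk)
2. the amount of target, in percent of the substrate charged of the flask you put first, at 12 min
3. the amount of target, in percent of the substrate charged of the flask you put last, at 12 min

Test that rule on the readings first: doubling the time multiplies the odds by 1.77 in eta (from 5.00 min to 10.0 min), and from 6.00 min to 12.0 min by 1.93 in epsilon and 2.38 in beta, so the rule bends under at the dilute end and over at the concentrated end. Solve each end separately, then, and rank the flasks between them by charge, since the odds rise from eta through epsilon to beta.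

Interpolate ln odds against ln charge between the bracketing runs in two ways, once from the target reading and once from the substrate reading, each taken against its complement. For dawn, between epsilon and beta, the ways give 5.45 and 5.50, which agree, so trust 84.5%.

For spring they part: eta at 12.0 min gives 1.45 by target and 1.30 by substrate, its pair overshooting closure by 2.7 percentage points. Neither reading of that pair can be singled out, so take the cheat to be the complement, which both ways lean on and which this pair does not obey, and drop it by dividing the two readings directly, which gives 1.36 for eta and 3.21 for epsilon. Commit therefore to this ratio, and call the spring odds at the time of reading 1.63, which is 62.0% of target, lying between the 1.70 of the target way and the 1.58 of the substrate way.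

The forecast, saying “I did not settle on a mechanism, so I interpolated this trend empirically in log-log form”, gave dawn > winter > dusk > summer > spring, with 84.5% (82.5% to 86.5%) first and 62.5% (59.5% to 65.5%) last.

The flasks give dawn > winter > dusk > summer > spring, with dawn at 84.2% and spring at 62.6%.

    substrate + free catalyst ⇌ catalyst intermediate A (K = 3200 M⁻¹, k = 8.08 × 10⁶ M⁻¹ s⁻¹)
    reagent + catalyst intermediate A ⇌ catalyst intermediate B (K = 1200 M⁻¹, k = 6.21 × 10⁵ M⁻¹ s⁻¹)
    catalyst intermediate B ⇌ by-product + catalyst intermediate C (K = 3.20 × 10⁻⁴ M, k = 6010 s⁻¹)
    catalyst intermediate C ⇌ catalyst intermediate D (K = 0.330, k = 67.2 s⁻¹)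
    catalyst intermediate D → free catalyst + target (k = 106 s⁻¹)

Neither end has come to rest at 12 min: spring still holds 37% of its substrate, and its target has moved by 5 points when read at 9.27 min or 15.7 min. Carry the odds on to 120 min: in proportion to time, the spring odds give 94.2%, and spring reaches 92.5%, less, with 7.54% of its substrate left. The dawn odds give 98.2%, and dawn reaches 98.7%, more, with 1.35% of its substrate left.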